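**Retrosynthetic overview**
- Target ⇐ allylic C–H oxidation of the terminal E-methyl of the 12'-deoxy epoxyquinol ⇐ ketal unmasking ⇐ hydroxyl-directed epoxidation of an (S)-dienol ⇐ CBS reduction of a quinone monoketal.
- The monoketal comes from regioselective mono-hydrolysis of a 2,5-disubstituted quinone bisketal. This leaves C=O where the carbinol is needed and keeps the future ketone masked.
- Key disconnections: both ring–substituent C–C bonds (ring–farnesyl, then ring–CH2OAc). Each is made from a quinone-bisketal vinyllithium, a quinone carbanion (masked β-acylvinyl anion) that reacts with farnesyl bromide and then with formaldehyde.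
- Ring order: the carbocycle is bought as an arene and dearomatised electrochemically at the start. The oxirane is the only ring built, in step 6.

Assumption: (2E,6E)-farnesol is taken as the cheap chain source (buying bromide 2 would delete step 1); "farnesyl" below means (2E,6E)-3,7,11-trimethyldodeca-2,6,10-trien-1-yl.

**Step 1**
Reactants: 1 (2E,6E)-farnesol
Product: 2 (2E,6E)-farnesyl bromide
Conditions: PBr3 (0.4 equiv), Et2O, −10 → 0 °C, 30 min; used crude
Reagents that add atoms: phosphorus tribromide, BrP(Br)Br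
Why: PBr3 bromination (SN2 on the phosphite ester of a primary allylic alcohol) at low temperature keeps the 2E,6E geometry and avoids allylic transposition.

**Step 2**
Reactants: 3 1,4-dibromo-2,5-dimethoxybenzene
Product: 4 1,4-dibromo-3,3,6,6-tetramethoxycyclohexa-1,4-diene (2,5-dibromobenzoquinone bisketal)
Conditions: anodic oxidation, Pt anode, undivided cell, 1% KOH/MeOH, 0 °C, constant current (ca. 3 F/mol)
Reagents that add atoms: methanol, CO
Why: Swenton-type anodic oxidation: two-electron oxidation of the hydroquinone dimethyl ether in basic methanol, with methoxide capture at both oxygen-bearing carbons, gives the quinone bisketal (dearomatisation); no stereocentre.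

**Step 3 (key step)**
Reactants: 4 1,4-dibromo-3,3,6,6-tetramethoxycyclohexa-1,4-diene; 2 (2E,6E)-farnesyl bromide
Product: 6 1-bromo-3,3,6,6-tetramethoxy-4-farnesylcyclohexa-1,4-diene, via vinyllithium 5 (not isolated)
Conditions: n-BuLi (1.0 equiv), THF, −78 °C, 20 min; CuI (10 mol %), then 2, −78 → −20 °C
Reagents that add atoms: none
Why: Br/Li exchange turns a quinone ring carbon (an acceptor position in the quinone) into a vinyl anion, a masked β-acylvinyl anion (d3 reagent), which under Cu catalysis displaces the primary allylic bromide at its α-carbon (SN2) with retention of the 2E,6E geometry; this umpolung alkylation joins two carbons that are both electrophilic in their native forms, and no stereocentre is formed.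

**Step 4**
Reactants: 6 1-bromo-3,3,6,6-tetramethoxy-4-farnesylcyclohexa-1,4-diene
Product: 10 (3,3-dimethoxy-6-oxo-4-farnesylcyclohexa-1,4-dien-1-yl)methyl acetate, via vinyllithium 7 (not isolated), via lithium alkoxide 8 (not isolated), via acetoxymethyl bisketal 9 (not isolated)
Conditions: n-BuLi (1.05 equiv), THF, −78 °C; CH2O (monomeric, from cracked paraformaldehyde), −78 → 0 °C; Ac2O (3 equiv), 0 °C → rt; then AcOH–H2O–THF, rt, 1 h
Reagents that add atoms: formaldehyde, C=O; acetic anhydride, CC(=O)OC(C)=O; water, O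
Why: The same reversed-polarity vinyl anion adds to formaldehyde, the alkoxide is acetylated in the flask, and dilute acid then hydrolyses only the ketal whose cation is delocalised onto the farnesyl-bearing carbon (the ketal next to the CH2OAc carbon), a regioselective bisketal mono-hydrolysis; no stereocentre.

**Step 5**
Reactants: 10 (3,3-dimethoxy-6-oxo-4-farnesylcyclohexa-1,4-dien-1-yl)methyl acetate
Product: 11 [(6S)-6-hydroxy-3,3-dimethoxy-4-farnesylcyclohexa-1,4-dien-1-yl]methyl acetate
Conditions: (R)-Me-CBS (0.2 equiv), catecholborane (1.5 equiv), toluene, −78 °C; cold aq. NaOH wash; used at once (Et3N-buffered)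
Reagents that add atoms: none
Why: Corey–Bakshi–Shibata reduction: the oxazaborolidine–borane complex binds the carbonyl anti to the α-branched (CH2OAc-bearing) alkenyl arm and delivers hydride 1,2 to one face, setting the (S)-carbinol (R in the target after the priority change).

**Step 6**
Reactants: 11 [(6S)-6-hydroxy-3,3-dimethoxy-4-farnesylcyclohexa-1,4-dien-1-yl]methyl acetate
Product: 12 [(1R,2R,6R)-2-hydroxy-5,5-dimethoxy-6-farnesyl-7-oxabicyclo[4.1.0]hept-3-en-3-yl]methyl acetate (OH cis to the oxirane oxygen)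
Conditions: VO(acac)2 (5 mol %), t-BuOOH (1.2 equiv, anhydrous), 2,6-lutidine (0.2 equiv), toluene, 0 °C
Reagents that add atoms: tert-butyl hydroperoxide, CC(C)(C)OO
Why: Sharpless–Michaelson vanadium-catalysed hydroxyl-directed epoxidation: the vanadate ester of the ring alcohol delivers oxygen to its own face and to the more electron-rich ring alkene (farnesyl-substituted; the other is deactivated by its allylic acetate, and the chain alkenes are not allylic alcohols), setting both oxirane carbons cis to OH.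

**Step 7**
Reactants: 12 [(1R,2R,6R)-2-hydroxy-5,5-dimethoxy-6-farnesyl-7-oxabicyclo[4.1.0]hept-3-en-3-yl]methyl acetate
Product: 13 [(1R,2R,6R)-2-hydroxy-5-oxo-6-farnesyl-7-oxabicyclo[4.1.0]hept-3-en-3-yl]methyl acetate
Conditions: 48% aq. HF–MeCN (1:20), 0 °C → rt
Reagents that add atoms: water, O
Why: Acid-catalysed ketal hydrolysis (oxocarbenium formation, water capture) unmasks the enone without touching the epoxide, the acetate or the three stereocentres.

**Step 8**
Reactants: 13 [(1R,2R,6R)-2-hydroxy-5-oxo-6-farnesyl-7-oxabicyclo[4.1.0]hept-3-en-3-yl]methyl acetate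
Product: 14 [(1R,2R,6R)-2-hydroxy-6-[(2E,6E,10E)-12-hydroxy-3,7,11-trimethyldodeca-2,6,10-trien-1-yl]-5-oxo-7-oxabicyclo[4.1.0]hept-3-en-3-yl]methyl acetate (CNP0336169.1)
Conditions: SeO2 (0.3 equiv), t-BuOOH (3 equiv), salicylic acid (0.1 equiv), CH2Cl2, 0 °C → rt, stopped at ca. 60% conversion, 13 recycled
Reagents that add atoms: tert-butyl hydroperoxide, CC(C)(C)OO (terminal oxygen source); selenium dioxide, O=[Se]=O (catalytic oxygen carrier)
Why: Sharpless SeO2/TBHP allylic oxidation (ene reaction, then [2,3]-sigmatropic shift) attacks the most electron-rich and least hindered alkene of a polyprenyl chain, the terminal isopropylidene, at its E-methyl group and gives the (E)-allylic alcohol; no stereocentre is touched.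

**Compound list**
1 | (2E,6E)-farnesol | OC/C=C(\C)CC/C=C(\C)CCC=C(C)C | starting material
2 | (2E,6E)-farnesyl bromide | BrC/C=C(\C)CC/C=C(\C)CCC=C(C)C | intermediate
3 | 1,4-dibromo-2,5-dimethoxybenzene | COc1cc(Br)c(OC)cc1Br | starting material
4 | 1,4-dibromo-3,3,6,6-tetramethoxycyclohexa-1,4-diene | COC1(OC)C=C(Br)C(OC)(OC)C=C1Br | intermediate
5 | (4-bromo-3,3,6,6-tetramethoxycyclohexa-1,4-dien-1-yl)lithium | [Li]C1=CC(OC)(OC)C(Br)=CC1(OC)OC | intermediate
6 | 1-bromo-3,3,6,6-tetramethoxy-4-farnesylcyclohexa-1,4-diene | COC1(OC)C=C(Br)C(OC)(OC)C=C1C/C=C(\C)CC/C=C(\C)CCC=C(C)C | intermediate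
7 | (3,3,6,6-tetramethoxy-4-farnesylcyclohexa-1,4-dien-1-yl)lithium | [Li]C1=CC(OC)(OC)C(C/C=C(\C)CC/C=C(\C)CCC=C(C)C)=CC1(OC)OC | intermediate
8 | lithium (3,3,6,6-tetramethoxy-4-farnesylcyclohexa-1,4-dien-1-yl)methanolate | [Li]OCC1=CC(OC)(OC)C(C/C=C(\C)CC/C=C(\C)CCC=C(C)C)=CC1(OC)OC | intermediate
9 | (3,3,6,6-tetramethoxy-4-farnesylcyclohexa-1,4-dien-1-yl)methyl acetate | CC(=O)OCC1=CC(OC)(OC)C(C/C=C(\C)CC/C=C(\C)CCC=C(C)C)=CC1(OC)OC | intermediate
10 | (3,3-dimethoxy-6-oxo-4-farnesylcyclohexa-1,4-dien-1-yl)methyl acetate | CC(=O)OCC1=CC(OC)(OC)C(C/C=C(\C)CC/C=C(\C)CCC=C(C)C)=CC1=O | intermediate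
11 | [(6S)-6-hydroxy-3,3-dimethoxy-4-farnesylcyclohexa-1,4-dien-1-yl]methyl acetate | CC(=O)OCC1=CC(OC)(OC)C(C/C=C(\C)CC/C=C(\C)CCC=C(C)C)=C[C@@H]1O | intermediate
12 | [(1R,2R,6R)-2-hydroxy-5,5-dimethoxy-6-farnesyl-7-oxabicyclo[4.1.0]hept-3-en-3-yl]methyl acetate | CC(=O)OCC1=CC(OC)(OC)[C@]2(C/C=C(\C)CC/C=C(\C)CCC=C(C)C)O[C@@H]2[C@@H]1O | intermediate
13 | [(1R,2R,6R)-2-hydroxy-5-oxo-6-farnesyl-7-oxabicyclo[4.1.0]hept-3-en-3-yl]methyl acetate | CC(=O)OCC1=CC(=O)[C@]2(C/C=C(\C)CC/C=C(\C)CCC=C(C)C)O[C@@H]2[C@@H]1O | intermediate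
14 | [(1R,2R,6R)-2-hydroxy-6-[(2E,6E,10E)-12-hydroxy-3,7,11-trimethyldodeca-2,6,10-trien-1-yl]-5-oxo-7-oxabicyclo[4.1.0]hept-3-en-3-yl]methyl acetate | CC(=O)OCC1=CC(=O)[C@]2(C/C=C(\C)CC/C=C(\C)CC/C=C(\C)CO)O[C@@H]2[C@@H]1O | target

**Step count**
Total: 8 steps. Longest linear sequence: 7 steps (steps 2–8, from 3).

**Three steps most likely to fail**

Step 6. The dienol ketal 11 ionises easily and can aromatise under Lewis-acidic vanadium, and the second ring alkene may compete. The fallback sets out from 10 and comes back at 13. It changes the masking group before the carbinol is made: 10 is transketalised with ethylene glycol (BF3·OEt2 cat., DME) to the spiro-dioxolane dienone F1. The same CBS reduction gives the spiro-dioxolane (S)-dienol F2, whose tethered ketal is much less prone to ionise. Ti(OiPr)4/t-BuOOH epoxidation of the allylic alcohol gives the spiro-dioxolane syn-epoxy alcohol F3, and aqueous HF in MeCN unmasks it to 13.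

Step 8. Late allylic oxidation of the fully functionalised 13 may give low conversion, internal-alkene oxidation or over-oxidation to the enal. The fallback sets out from 10 and comes back at 14. The oxidation is moved to the robust dienone: SeO2/t-BuOOH on 10 gives the 12'-hydroxy dienone F4, which is silylated (TBSCl, imidazole) to the 12'-silyl ether dienone F5. CBS reduction as in step 5 gives the silyl ether (S)-dienol F6, and vanadium-directed epoxidation as in step 6 gives the silyl ether epoxy alcohol F7 (the silyl ether keeps the chain-end allylic alcohol from being epoxidised). Aqueous HF in MeCN then removes ketal and silyl group together and gives 14.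

Step 5. Both arms of the ketone are alkenyl, so the CBS catalyst distinguishes them only through the α-CH2OAc branch and the ee may be moderate. The fallback sets out from 10 and comes back at 11. Luche reduction (NaBH4, CeCl3, MeOH, −78 °C) gives the racemic dienol F8. Lipase kinetic resolution (CAL-B, vinyl butanoate, MTBE) acylates the (R)-enantiomer to the (R)-butanoate F9 (Kazlauskas rule); the unreacted (S)-alcohol is 11 and is separated by chromatography on Et3N-treated silica.

**Further compounds**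
F1 | step 6 | (8-oxo-10-farnesyl-1,4-dioxaspiro[4.5]deca-6,9-dien-7-yl)methyl acetate | CC(=O)OCC1=CC2(OCCO2)C(C/C=C(\C)CC/C=C(\C)CCC=C(C)C)=CC1=O
F2 | step 6 | [(8S)-8-hydroxy-10-farnesyl-1,4-dioxaspiro[4.5]deca-6,9-dien-7-yl]methyl acetate | CC(=O)OCC1=CC2(OCCO2)C(C/C=C(\C)CC/C=C(\C)CCC=C(C)C)=C[C@@H]1O
F3 | step 6 | [(1'R,2'R,6'R)-2'-hydroxy-6'-farnesylspiro[1,3-dioxolane-2,5'-[7]oxabicyclo[4.1.0]hept[3]en]-3'-yl]methyl acetate | CC(=O)OCC1=CC2(OCCO2)[C@]3(C/C=C(\C)CC/C=C(\C)CCC=C(C)C)O[C@@H]3[C@@H]1O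
F4 | step 8 | [3,3-dimethoxy-6-oxo-4-[(2E,6E,10E)-12-hydroxy-3,7,11-trimethyldodeca-2,6,10-trien-1-yl]cyclohexa-1,4-dien-1-yl]methyl acetate | CC(=O)OCC1=CC(OC)(OC)C(C/C=C(\C)CC/C=C(\C)CC/C=C(\C)CO)=CC1=O
F5 | step 8 | [3,3-dimethoxy-6-oxo-4-[(2E,6E,10E)-12-(tert-butyldimethylsilyloxy)-3,7,11-trimethyldodeca-2,6,10-trien-1-yl]cyclohexa-1,4-dien-1-yl]methyl acetate | CC(=O)OCC1=CC(OC)(OC)C(C/C=C(\C)CC/C=C(\C)CC/C=C(\C)CO[Si](C)(C)C(C)(C)C)=CC1=O
F6 | step 8 | [(6S)-6-hydroxy-3,3-dimethoxy-4-[(2E,6E,10E)-12-(tert-butyldimethylsilyloxy)-3,7,11-trimethyldodeca-2,6,10-trien-1-yl]cyclohexa-1,4-dien-1-yl]methyl acetate | CC(=O)OCC1=CC(OC)(OC)C(C/C=C(\C)CC/C=C(\C)CC/C=C(\C)CO[Si](C)(C)C(C)(C)C)=C[C@@H]1O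
F7 | step 8 | [(1R,2R,6R)-2-hydroxy-5,5-dimethoxy-6-[(2E,6E,10E)-12-(tert-butyldimethylsilyloxy)-3,7,11-trimethyldodeca-2,6,10-trien-1-yl]-7-oxabicyclo[4.1.0]hept-3-en-3-yl]methyl acetate | CC(=O)OCC1=CC(OC)(OC)[C@]2(C/C=C(\C)CC/C=C(\C)CC/C=C(\C)CO[Si](C)(C)C(C)(C)C)O[C@@H]2[C@@H]1O
F8 | step 5 | racemic (6-hydroxy-3,3-dimethoxy-4-farnesylcyclohexa-1,4-dien-1-yl)methyl acetate | CC(=O)OCC1=CC(OC)(OC)C(C/C=C(\C)CC/C=C(\C)CCC=C(C)C)=CC1O
F9 | step 5 | [(6R)-6-(butanoyloxy)-3,3-dimethoxy-4-farnesylcyclohexa-1,4-dien-1-yl]methyl acetate | CC(=O)OCC1=CC(OC)(OC)C(C/C=C(\C)CC/C=C(\C)CCC=C(C)C)=C[C@H]1OC(=O)CCC
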